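**Assumption:** the target has no stereocentre, so "single isomer" is read as the (E)-alkene; LiN(iPr)2, LiTMP (lithium 2,2,6,6-tetramethylpiperidide) and LiOMe are used as purchased reagents.

## Retrosynthetic overview

1. Chiricanine C ⇐ its MOM ether (acetal cleavage) ⇐ aryl bromide + styrene (Heck reaction, sets the E-alkene).
2. Key disconnection: the aryl–OMe bond together with the neighbouring aryl–prenyl bond ⇐ a 3-alkoxyaryne + methoxide + prenyl bromide (new one-pot vicinal methoxy-prenylation).
3. Aryne precursor: the symmetric 3,5-dibromo-4-prenylphenyl MOM ether ⇐ 3,5-dibromophenol, by lithiation between the two bromines and prenylation.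
4. No ring is formed: the central benzene ring comes from 3,5-dibromophenol and the phenyl ring from styrene.

## Route

**Step 1**
Reactants: 1 3,5-dibromophenol; 2 chloromethyl methyl ether
Product: 3 1,3-dibromo-5-(methoxymethoxy)benzene
Conditions: NaH (1.2 equiv), MOMCl (1.2 equiv), THF/DMF, 0 °C to rt
Reagents that add atoms: chloromethyl methyl ether, COCCl
Why: Williamson-type O-alkylation of the sodium phenoxide gives the MOM ether, which survives the lithium amide steps and later steers the aryne regiochemistry by induction.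

**Step 2**
Reactants: 3 1,3-dibromo-5-(methoxymethoxy)benzene; 4 1-bromo-3-methylbut-2-ene (prenyl bromide)
Product: 6 1,3-dibromo-5-(methoxymethoxy)-2-(3-methylbut-2-en-1-yl)benzene, via 2,6-dibromo-4-(methoxymethoxy)phenyllithium 5 (not isolated)
Conditions: LiN(iPr)2 (1.05 equiv), THF, −78 °C, 1 h; then CuBr·SMe2 (10 mol%), prenyl bromide (1.5 equiv), −78 to −20 °C
Reagents that add atoms: 1-bromo-3-methylbut-2-ene, CC(C)=CCBr
Why: Acidity-controlled ortho-lithiation removes the ring proton flanked by two bromines (the most acidic position, the aryllithium being stable at −78 °C), and SN2 allylic substitution catalysed by monovalent copper gives the linear prenyl arene as a symmetric product.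

**Step 3**
Reactants: 6 1,3-dibromo-5-(methoxymethoxy)-2-(3-methylbut-2-en-1-yl)benzene; 7 lithium methoxide; 4 1-bromo-3-methylbut-2-ene
Product: 11 1-bromo-3-methoxy-5-(methoxymethoxy)-2,4-bis(3-methylbut-2-en-1-yl)benzene, via 2,4-dibromo-6-(methoxymethoxy)-3-prenylphenyllithium 8 (not isolated), via 5-bromo-3-(methoxymethoxy)-6-prenylbenzyne 9 (not isolated), via 4-bromo-2-methoxy-6-(methoxymethoxy)-3-prenylphenyllithium 10 (not isolated)
Conditions: LiOMe (5 equiv), THF–DMPU (9:1), −40 °C; LiTMP (1.15 equiv) added over 1 h, then to 0 °C; then CuBr·SMe2 (20 mol%), prenyl bromide (3 equiv), −40 °C to rt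
Reagents that add atoms: lithium methoxide, [Li+].[O-]C; 1-bromo-3-methylbut-2-ene, CC(C)=CCBr
Why: Proposed new method: one-pot vicinal methoxy-prenylation of an aryne – LiTMP removes one of the two equivalent ring protons of 6 (flanked by OMOM and Br), aryllithium 8 loses LiBr on warming to give 3-alkoxyaryne 9, the inductively withdrawing OMOM group distorts the triple bond so that small methoxide attacks the distal carbon (next to the prenyl group) and forms the aryl–OMe bond, the charge arrives between OMe and OMOM as the doubly chelated and hindered aryllithium 10 (too crowded to add to 9 and, being an anion, protected from a second deprotonation), and copper-catalysed SN2 substitution on prenyl bromide then gives 11; the closest known reaction types are alkoxide addition to LiTMP-generated arynes (aryl ether synthesis) and three-component aryne couplings in which a magnesium amide or thiolate adds and the new arylmetal is allylated under copper catalysis, the alkoxide/allyl halide combination not having been shown.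

**Step 4**
Reactants: 11 1-bromo-3-methoxy-5-(methoxymethoxy)-2,4-bis(3-methylbut-2-en-1-yl)benzene; 12 styrene
Product: 13 3-methoxy-5-(methoxymethoxy)-2,4-bis(3-methylbut-2-en-1-yl)-1-[(E)-2-phenylethenyl]benzene
Conditions: styrene (2 equiv), Pd(OAc)2 (5 mol%), P(o-tol)3 (10 mol%), K2CO3 (2 equiv), n-Bu4NBr (20 mol%), DMF, 100 °C
Reagents that add atoms: styrene, C=Cc1ccccc1
Why: Mizoroki–Heck reaction – oxidative addition at the only C–Br bond, syn-insertion of styrene at its terminal carbon and syn-β-hydride elimination give the E-stilbene, while the MOM ether, the OMe group and the trisubstituted prenyl alkenes are inert.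

**Step 5**
Reactants: 13 3-methoxy-5-(methoxymethoxy)-2,4-bis(3-methylbut-2-en-1-yl)-1-[(E)-2-phenylethenyl]benzene
Product: 14 chiricanine C, 3-methoxy-2,4-bis(3-methylbut-2-en-1-yl)-5-[(E)-2-phenylethenyl]phenol
Conditions: HCl (1.25 M in MeOH), rt to 40 °C; NaHCO3 quench
Reagents that add atoms: none
Why: Acid-catalysed acetal (MOM) solvolysis in methanol frees the phenol; dilute acid at or below 40 °C is mild enough to leave the ortho-prenyl group uncyclised (no chroman) and the E-alkene unisomerised.

## Compound list

1 | 3,5-dibromophenol | Oc1cc(Br)cc(Br)c1 | starting material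
2 | chloromethyl methyl ether | COCCl | starting material
3 | 1,3-dibromo-5-(methoxymethoxy)benzene | COCOc1cc(Br)cc(Br)c1 | intermediate
4 | 1-bromo-3-methylbut-2-ene (prenyl bromide) | CC(C)=CCBr | starting material
5 | [2,6-dibromo-4-(methoxymethoxy)phenyl]lithium | [Li]c1c(Br)cc(OCOC)cc1Br | intermediate
6 | 1,3-dibromo-5-(methoxymethoxy)-2-(3-methylbut-2-en-1-yl)benzene | CC(C)=CCc1c(Br)cc(OCOC)cc1Br | intermediate
7 | lithium methoxide | [Li+].[O-]C | starting material
8 | [2,4-dibromo-6-(methoxymethoxy)-3-(3-methylbut-2-en-1-yl)phenyl]lithium | [Li]c1c(Br)c(CC=C(C)C)c(Br)cc1OCOC | intermediate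
9 | 5-bromo-3-(methoxymethoxy)-6-(3-methylbut-2-en-1-yl)-1,2-didehydrobenzene (aryne) | COCOC1=CC(Br)=C(CC=C(C)C)C#C1 | intermediate
10 | [4-bromo-2-methoxy-6-(methoxymethoxy)-3-(3-methylbut-2-en-1-yl)phenyl]lithium | [Li]c1c(OC)c(CC=C(C)C)c(Br)cc1OCOC | intermediate
11 | 1-bromo-3-methoxy-5-(methoxymethoxy)-2,4-bis(3-methylbut-2-en-1-yl)benzene | COCOc1cc(Br)c(CC=C(C)C)c(OC)c1CC=C(C)C | intermediate
12 | styrene | C=Cc1ccccc1 | starting material
13 | 3-methoxy-5-(methoxymethoxy)-2,4-bis(3-methylbut-2-en-1-yl)-1-[(E)-2-phenylethenyl]benzene | COCOc1cc(/C=C/c2ccccc2)c(CC=C(C)C)c(OC)c1CC=C(C)C | intermediate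
14 | chiricanine C, 3-methoxy-2,4-bis(3-methylbut-2-en-1-yl)-5-[(E)-2-phenylethenyl]phenol | COc1c(CC=C(C)C)c(O)cc(/C=C/c2ccccc2)c1CC=C(C)C | target

## Step count and risks

Total step count: 5. Longest linear sequence: 5 steps (1 → 3 → 6 → 11 → 13 → 14).

**Step 3 (proposed new method, most likely to fail).** Methoxide may add to aryne 9 too slowly, so that amine or aryllithium addition, or a second elimination, wins. The fallback uses known chemistry, sets out from 6 and comes back at 11. Mono-hydroxylation of one of the two equivalent C–Br bonds (Pd2(dba)3/t-BuXPhos, KOH, dioxane–H2O, 80 °C, 6 in slight excess) gives 3-bromo-5-(methoxymethoxy)-2-(3-methylbut-2-en-1-yl)phenol F1. O-Alkylation with tert-butyl 2-methylbut-3-en-2-yl carbonate under zerovalent palladium catalysis (Pd(PPh3)4, THF, 0 °C) gives the tertiary allyl ether 1-bromo-5-(methoxymethoxy)-3-[(2-methylbut-3-en-2-yl)oxy]-2-(3-methylbut-2-en-1-yl)benzene F2. Thermal aromatic Claisen rearrangement (N,N-diethylaniline, 130 °C) into the only free ortho position gives 3-bromo-5-(methoxymethoxy)-2,6-bis(3-methylbut-2-en-1-yl)phenol F3. O-Methylation (MeI, K2CO3, acetone, 50 °C) then gives 11.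

**Step 2.** Lithiation could occur partly next to the MOM group instead of between the bromines, or the hindered aryllithium could decompose before it is allylated. The fallback enforces the site sterically, sets out from 1 and comes back at 6. Silylation (NaH, i-Pr3SiCl, THF) gives (3,5-dibromophenoxy)tri(propan-2-yl)silane F4, whose bulky silyl group shields both positions next to oxygen. LiN(iPr)2 at −78 °C then gives [2,6-dibromo-4-(tri(propan-2-yl)silyloxy)phenyl]lithium F5. Copper-catalysed reaction with prenyl bromide gives [3,5-dibromo-4-(3-methylbut-2-en-1-yl)phenoxy]tri(propan-2-yl)silane F6. n-Bu4NF in THF frees 3,5-dibromo-4-(3-methylbut-2-en-1-yl)phenol F7, and MOMCl/NaH converts it into 6.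

**Step 4.** The bromide sits next to a prenyl group, which slows insertion, and a palladium hydride could shift the prenyl double bonds. The fallback sets out from 11 and comes back at 13. It is a Suzuki–Miyaura coupling with commercial (E)-2-phenylethenylboronic acid pinacol ester (Pd(OAc)2/SPhos, K3PO4, toluene–H2O, 80 °C), which transfers the intact E-styryl unit without a hydride stage. It makes no compound outside the list (F0).

## Further compounds

F1 | step 3 | 3-bromo-5-(methoxymethoxy)-2-(3-methylbut-2-en-1-yl)phenol | COCOc1cc(O)c(CC=C(C)C)c(Br)c1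
F2 | step 3 | 1-bromo-5-(methoxymethoxy)-3-[(2-methylbut-3-en-2-yl)oxy]-2-(3-methylbut-2-en-1-yl)benzene | COCOc1cc(OC(C)(C)C=C)c(CC=C(C)C)c(Br)c1
F3 | step 3 | 3-bromo-5-(methoxymethoxy)-2,6-bis(3-methylbut-2-en-1-yl)phenol | COCOc1cc(Br)c(CC=C(C)C)c(O)c1CC=C(C)C
F4 | step 2 | (3,5-dibromophenoxy)tri(propan-2-yl)silane | CC(C)[Si](Oc1cc(Br)cc(Br)c1)(C(C)C)C(C)C
F5 | step 2 | [2,6-dibromo-4-(tri(propan-2-yl)silyloxy)phenyl]lithium | [Li]c1c(Br)cc(O[Si](C(C)C)(C(C)C)C(C)C)cc1Br
F6 | step 2 | [3,5-dibromo-4-(3-methylbut-2-en-1-yl)phenoxy]tri(propan-2-yl)silane | CC(C)=CCc1c(Br)cc(O[Si](C(C)C)(C(C)C)C(C)C)cc1Br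
F7 | step 2 | 3,5-dibromo-4-(3-methylbut-2-en-1-yl)phenol | CC(C)=CCc1c(Br)cc(O)cc1Br
F0 | step 4 | none | none
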